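**Strategy**

Everything rests on cutting the bond between C2 of the resorcinol ring (ring A) and the benzylic CH2 of the catechol ring (ring C). The key step exploits a matched innate polarity: C2 of ring A is para to the C5 hydroxyl and ortho to the C3 hydroxyl, hence the most nucleophilic carbon, while the CH2 sits para to the C4 hydroxyl of ring C and is therefore the exocyclic carbon of a para-quinone methide. A biomimetic Friedel–Crafts hydroxybenzylation joins unprotected isorhapontigenin, which already holds the complete (E)-stilbene, with 3,4-dihydroxybenzyl alcohol in one operation, with no protecting group and no prefunctionalisation of either partner.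

Key step: step 1

Remark on numbering: ring A is the resorcinol ring, numbered from the carbon that bears the alkene (C1); ring B is the 4-hydroxy-3-methoxyphenyl ring; ring C is the catechol ring.

Assumption: isorhapontigenin (1) and 3,4-dihydroxybenzyl alcohol (2) are catalogue compounds and are used as bought.

**Route**

Step 1
Reactants: 1 isorhapontigenin, (E)-5-[2-(4-hydroxy-3-methoxyphenyl)ethenyl]benzene-1,3-diol; 2 3,4-dihydroxybenzyl alcohol, 4-(hydroxymethyl)benzene-1,2-diol
Product: 4 gnetupendin B, via para-quinone methide 3 (not isolated)
Conditions: TsOH·H2O (5 mol%), degassed MeCN, 40 °C, Ar, dark; 2 (1 equiv) added over 3 h to 1 (3 equiv); excess 1 recovered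
Reagents that add atoms: none
Why: Acid-assisted loss of water from 2 gives the para-quinone methide 3 (or its O-protonated form), and C2 of ring A of 1 adds to its exocyclic carbon in a 1,6-conjugate addition, after which tautomerisation of the cyclohexadienone restores both arenes. The closest known reaction type is the Friedel–Crafts hydroxybenzylation of phenols by quinone methides, the elementary step of novolac formation and of the alkylation of 5-substituted resorcinols. No ring is closed and no stereocentre is formed; the (E)-alkene should not be touched by catalytic acid in the dark. The step needs site selectivity for C2 (equivalent to C6) over C4 of ring A, for ring A over rings B and C and the alkene, and for mono- over bis-benzylation. C2 is para to the C5 hydroxyl and ortho to the C3 hydroxyl, the kinetic position in alkylations of orcinol- and olivetol-type resorcinols, and it is present twice, whereas the oxygen substituents of rings B and C are ortho to each other and do not reinforce one carbon. Excess 1 and slow addition of 2 keep the concentration of 3 low and should suppress a second benzylation and self-condensation of 2.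

**Compound list**

1 | isorhapontigenin, (E)-5-[2-(4-hydroxy-3-methoxyphenyl)ethenyl]benzene-1,3-diol | COc1cc(/C=C/c2cc(O)cc(O)c2)ccc1O | starting material
2 | 3,4-dihydroxybenzyl alcohol, 4-(hydroxymethyl)benzene-1,2-diol | OCc1ccc(O)c(O)c1 | starting material
3 | 2-hydroxy-4-methylidenecyclohexa-2,5-dien-1-one (para-quinone methide of 2) | C=C1C=CC(=O)C(O)=C1 | intermediate
4 | gnetupendin B, 4-[[2,4-dihydroxy-6-[(E)-2-(4-hydroxy-3-methoxyphenyl)ethenyl]phenyl]methyl]benzene-1,2-diol | COc1cc(/C=C/c2cc(O)cc(O)c2Cc2ccc(O)c(O)c2)ccc1O | target

**Step count and risks**

Total step count: 1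
Longest linear sequence: 1 step

Steps most likely to fail: the route has a single step, so it is the only entry.

Step 1. Three processes may spoil it:
- attack of the quinone methide at C4 of ring A instead of C2, or a second benzylation at C6;
- self-condensation of the benzyl alcohol through ring C;
- acid-induced oligomerisation of the electron-rich stilbene.

Fallback (known chemistry, site fixed by a halogen): it sets out from 1. Perbenzylation (BnBr, K2CO3, DMF, rt) should give the tris(benzyl ether) of isorhapontigenin F1. NBS in CH2Cl2 at 0 °C should brominate ring A at C2, para to the C5 ether, to give the 2-bromo tris(benzyl ether) F2. Commercial 3,4-bis(benzyloxy)benzyl chloride is treated with Zn dust and LiCl in THF at rt to give [3,4-bis(benzyloxy)benzyl]zinc chloride F3. Negishi coupling of F2 with F3 (Pd(OAc)2, SPhos, THF, 60 °C, zerovalent palladium formed in the flask) should give pentabenzyl gnetupendin B F4. BCl3 with pentamethylbenzene in CH2Cl2 at −78 °C should then remove all five benzyl groups without touching the alkene or the methyl ether. The fallback comes back to the route at 4.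

Further compounds
F1 | step 1 | tris(benzyl ether) of isorhapontigenin, (E)-1,3-bis(benzyloxy)-5-[2-(4-benzyloxy-3-methoxyphenyl)ethenyl]benzene | COc1cc(/C=C/c2cc(OCc3ccccc3)cc(OCc3ccccc3)c2)ccc1OCc1ccccc1
F2 | step 1 | 2-bromo tris(benzyl ether), (E)-1,5-bis(benzyloxy)-2-bromo-3-[2-(4-benzyloxy-3-methoxyphenyl)ethenyl]benzene | COc1cc(/C=C/c2cc(OCc3ccccc3)cc(OCc3ccccc3)c2Br)ccc1OCc1ccccc1
F3 | step 1 | [3,4-bis(benzyloxy)benzyl]zinc chloride | Cl[Zn]Cc1ccc(OCc2ccccc2)c(OCc2ccccc2)c1
F4 | step 1 | pentabenzyl gnetupendin B, (E)-1,5-bis(benzyloxy)-2-[3,4-bis(benzyloxy)benzyl]-3-[2-(4-benzyloxy-3-methoxyphenyl)ethenyl]benzene | COc1cc(/C=C/c2cc(OCc3ccccc3)cc(OCc3ccccc3)c2Cc2ccc(OCc3ccccc3)c(OCc3ccccc3)c2)ccc1OCc1ccccc1
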